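The earlier runs and the new flask stem from a simulated flask for an exercise; scatter was added.

| setting | south | south-east | flask |
|---|---|---|---|
| Z | 0.010 M | 0.010 M | 0.010 M |
| L | 0.020 M | 0.020 M | 0.0200 M |
| Q | 10 mM | 6.7 mM | 10.0 mM |
| E | 0.22 mM | 0.22 mM | 0.22 mM |
| remark | the very flask that is asked about, followed so far | run made earlier |  |
| volume of the second phase over the first |  |  | 0.50 |

| run | time / min | D / % |
|---|---|---|
| south | 0.250 | 0 |
| south | 0.667 | 0 |
| south | 1.33 | 2 |
| south | 2.00 | 6 |
| south | 3.00 | 4 |
| south | 4.00 | 9 |
| south | 5.00 | 11 |
| south-east | 0.833 | 1 |
| south-east | 2.50 | 5 |
| south-east | 5.00 | 11 |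
| south-east | 6.00 | 11 |
| south-east | 10.0 | 14 |
| south-east | 12.0 | 17 |
| south-east | 15.0 | 18 |

(scatter of a reading: 2 percentage points)

- factor on the rate of making D when 50 % of the Z are converted if L is charged twice over
- factor on the rate when 50 % of the Z are converted if E is charged at 0.020 mM instead

- in the second phase: L, J; everything else is in the first
- charges count per volume of the first phase; a concentration in a rate is the amount of a species over the volume of its own phase; every rate counts per litre of the first phase
- candidate steps: E + L <-> G + J; Z + G -> D + E; Z + Q -> X
- the earlier runs hold the two phases in the same ratio of volumes as the flask asked about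
- no earlier run changes the charge of E; that part of a forecast is a guess
- no earlier run changes the charge of L; that part of a forecast is a guess

1. Whatever the recipe, E plus G stays equal to the catalyst charged; these two are the resting states of the catalyst. D comes from Z + G, and at 50 % conversion every variant holds the same Z. So the factor on the rate is the factor on the catalyst charge times the factor on the share held as G.

2. The readings give no direct view of that share. The south-east run has 11 % D at 5.00 min but 18 % at 15.0 min, so the rate falls early. South reads 11 % at 5.00 min despite its different Q. As my own guess, I take about half of the catalyst as G at 50 % conversion.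

3. Turn L first. Doubling it roughly doubles G over E. From an even split, my factor on the rate is 1.33. No run tests this.

4. Now turn E. Call the new charge over the old the charge factor, here 0.0909. Less catalyst should make less J by the same conversion, so the G share should rise. The share cannot pass the whole charge, so from my even split I expect between 0.0909 and 0.182.

The forecast gives 1.8 for L, above my 1.33, and 0.11 for E, inside my range; it takes the rate as linear in catalyst and then adds “If Q competes, less J forms with little catalyst, which raises this somewhat”.

The simulation gives 1.27 and 0.150.

    E + L ⇌ G + J (K = 0.0764, k = 8410 M⁻¹ min⁻¹)
    Z + G → D + E (k = 163 M⁻¹ min⁻¹)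
    Z + Q → X (k = 10.1 M⁻¹ min⁻¹)

At 50 % conversion in this flask, E is 47.0 % of the catalyst, so G holds 53.0 %, and doubled L lifts that share to 67.3 %. In the flask charged with 0.020 mM, E is 12.5 %, so G holds 87.5 %, and the charge factor times 1.65 gives 0.150. In this flask at 5.76 min, the half-life of L by the forward step alone is 0.42 min, shorter than the 11 min half-life of Z by Z + Q. At 40.0 min this flask holds X at 69.6 % and D at 22.4 %.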